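A direct plan would hang the 2-arylallyl alcohol A1, which already carries rings B and D, on a phenol oxygen of ring A to give the allyl aryl ether A2, would move the allyl group to carbon by aromatic Claisen rearrangement to give the C-allyl phenol A3, and would close ring C last by enantioselective anti-Markovnikov hydroetherification to the silyl ether A4 of the target. Its weakest steps would be the ring closure, because C3 would have to be set by hydrogen-atom transfer to a planar benzylic radical, a control without reliable precedent, and the O-to-C allyl shift, because it would need about 190 °C on a chelated hydroxy aldehyde, where abnormal Claisen and dihydrobenzofuran-forming paths would compete.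

The new route cuts the C3–C1′ bond between rings C and B. Rings C and D would be closed on separate halves by the same π-acid-catalysed alkyne hydroarylation; the key step would join the halves by an enantioselective reductive Heck hydroarylation of the C3=C4 bond of the ring A/C 2H-chromene with the ring B/D aryl bromide. It exploits that C4 is benzylic to ring A and shielded by the peri 5-methoxy group, so the aryl group goes to C3, and that the adduct has no syn β-hydrogen, so formate ends the cycle. One operation forms C3–C1′ and sets C3, without allyl shift or radical ring closure.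

Key step: step 7

Remark on the chemistry: atom numbers follow the isoflavan skeleton (O1, C2, C3, C4 in ring C, C4a to C8a in ring A, primed numbers in ring B); ring D is the dimethylpyran fused to ring B.

Remark on the chemistry: in the coupling step formate is used as its trialkylammonium salt in dry acetonitrile, so that the aryl silyl ether is not exposed to an alkali carboxylate in a dipolar aprotic solvent.

Step 1
Reactants: 1 2,4,6-trihydroxybenzaldehyde
Product: 2 2,6-dihydroxy-4-methoxybenzaldehyde
Conditions: Me2SO4 (1.0 equiv), K2CO3 (1.0 equiv), acetone, 0 °C → rt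
Reagents that add atoms: dimethyl sulfate, COS(=O)(=O)OC
Why: Williamson O-methylation should take only the 4-OH, the most acidic hydroxyl (para to the formyl group) and the only one not held in a hydrogen bond to it, and it leaves a symmetric product with two equivalent OH groups.

Step 2
Reactants: 2 2,6-dihydroxy-4-methoxybenzaldehyde; 3 3-bromoprop-1-yne (propargyl bromide)
Product: 4 2-hydroxy-4-methoxy-6-(prop-2-yn-1-yloxy)benzaldehyde
Conditions: 3 (1.05 equiv), K2CO3 (1.1 equiv), DMF, 0 °C → rt
Reagents that add atoms: none
Why: Williamson etherification with the primary propargylic bromide should stop at the mono-ether, because the two OH groups of 2 are equivalent and the one left in 4 is locked in a hydrogen bond to the formyl group and is a far poorer nucleophile.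

Step 3
Reactants: 4 2-hydroxy-4-methoxy-6-(prop-2-yn-1-yloxy)benzaldehyde
Product: 5 7-hydroxy-5-methoxy-2H-chromene-8-carbaldehyde
Conditions: [(t-Bu)2(2-biphenylyl)P]Au(MeCN)SbF6 (2 mol%), CH2Cl2, rt
Reagents that add atoms: none
Why: Intramolecular alkyne hydroarylation by a cationic π-acid of monovalent gold (6-endo-dig attack of the arene on the activated alkyne, then protodeauration) should close the 2H-pyran at the only free carbon ortho to the ether oxygen, which is activated by the para OH and the ortho methoxy group, and it puts the C3=C4 double bond in place.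

Step 4
Reactants: 6 4-bromobenzene-1,3-diol
Product: 7 2-bromo-5-(tert-butyldimethylsilyloxy)phenol
Conditions: TBSCl (1.0 equiv), imidazole (2.2 equiv), DMF, −20 → 0 °C
Reagents that add atoms: tert-butyldimethylsilyl chloride, CC(C)(C)[Si](C)(C)Cl
Why: O-silylation with the bulky silyl chloride should take the OH para to bromine, because the other OH is flanked by the bromine atom, so that the oxygen that must become the ring D oxygen stays free.

Step 5
Reactants: 7 2-bromo-5-(tert-butyldimethylsilyloxy)phenol; 8 3-chloro-3-methylbut-1-yne
Product: 9 tert-butyl{4-bromo-3-[(2-methylbut-3-yn-2-yl)oxy]phenoxy}dimethylsilane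
Conditions: 8 (1.5 equiv), DBU (1.6 equiv), CuCl2·2H2O (1 mol%), dry MeCN, 0 °C → rt
Reagents that add atoms: none
Why: Copper-catalysed propargylic etherification (attack of the phenoxide on a copper-bound propargyl electrophile formed from the tertiary chloride) should put the 1,1-dimethylpropargyl group on the only free OH, and the aryl silyl ether should survive the amidine base in the dry, aprotic medium.

Step 6
Reactants: 9 tert-butyl{4-bromo-3-[(2-methylbut-3-yn-2-yl)oxy]phenoxy}dimethylsilane
Product: 10 tert-butyl[(8-bromo-2,2-dimethyl-2H-chromen-5-yl)oxy]dimethylsilane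
Conditions: [(t-Bu)2(2-biphenylyl)P]Au(MeCN)SbF6 (2 mol%), CH2Cl2, rt
Reagents that add atoms: none
Why: The same 6-endo-dig alkyne hydroarylation by the cationic gold π-acid should close ring D at the only free ortho carbon, the nucleophilic position between the two oxygen substituents, helped by the gem-dimethyl group, while the C–Br bond and the silyl ether are inert to the catalyst.

Step 7
Reactants: 5 7-hydroxy-5-methoxy-2H-chromene-8-carbaldehyde; 10 tert-butyl[(8-bromo-2,2-dimethyl-2H-chromen-5-yl)oxy]dimethylsilane
Product: 11 (3R)-3-[5-(tert-butyldimethylsilyloxy)-2,2-dimethyl-2H-chromen-8-yl]-7-hydroxy-5-methoxy-3,4-dihydro-2H-chromene-8-carbaldehyde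
Conditions: Pd(dba)2 (5 mol%), Xyl-SDP(O) (6 mol%; chiral spirobiindane bisphosphine monoxide, antipode fixed in a first screen to give 3R), 5 (1.0 equiv), 10 (1.3 equiv), HCO2H (2.0 equiv), i-Pr2NEt (3.0 equiv), dry MeCN, 60 °C, Ar
Reagents that add atoms: none
Why: Proposed new method: an enantioselective intermolecular reductive Heck hydroarylation, in which zerovalent palladium inserts into the C–Br bond of 10, the arylpalladium bromide (with the hemilabile P=O arm of the ligand opened) binds one face of the C3=C4 bond of 5 and adds syn across it, aryl to C3 and palladium to C4, and formate then replaces bromide, loses CO2 and leaves a hydride that is reductively eliminated with C4. The closest known reaction types are the racemic palladium-mediated oxyarylation and hydroarylation of 2H-chromenes, which place the aryl group at C3, and the enantioselective reductive Heck hydroarylation of norbornenes and related cyclic alkenes with chiral phosphine ligands. No ring is closed: the step joins the ring A/C half to the ring B/D half through the new C3–C1′ bond. The only new stereocentre, C3, is set in the migratory insertion by the chiral ligand, which decides the alkene face that meets the aryl group, and the later C4–H bond formation cannot touch it. The step needs regioselectivity, which the substrate secures because palladium at C4 is an η3-benzyl species stabilised by the electron-rich ring A and because the peri 5-methoxy group shields C4 from the incoming aryl group, and chemoselectivity against the ring D double bonds of 10 and 11, which are flanked by a quaternary carbon and should insert far more slowly. β-Hydride elimination to the isoflav-3-ene is blocked because the only β-hydrogen, at C3, is anti to palladium after syn addition, so that reduction by formate is the open path.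

Step 8
Reactants: 11 (3R)-3-[5-(tert-butyldimethylsilyloxy)-2,2-dimethyl-2H-chromen-8-yl]-7-hydroxy-5-methoxy-3,4-dihydro-2H-chromene-8-carbaldehyde
Product: 12 (3R)-7-hydroxy-3-(5-hydroxy-2,2-dimethyl-2H-chromen-8-yl)-5-methoxy-3,4-dihydro-2H-chromene-8-carbaldehyde
Conditions: TBAF (1.2 equiv), AcOH (1.2 equiv), THF, 0 °C
Reagents that add atoms: none
Why: Fluoride-driven cleavage of the aryl silyl ether (strong Si–F bond), buffered with acetic acid, should free the 4′-OH without touching the aldehyde, the ring D double bond or the non-acidic C3–H stereocentre.

**Compound list**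
1 | 2,4,6-trihydroxybenzaldehyde | O=Cc1c(O)cc(O)cc1O | starting material
2 | 2,6-dihydroxy-4-methoxybenzaldehyde | COc1cc(O)c(C=O)c(O)c1 | intermediate
3 | 3-bromoprop-1-yne (propargyl bromide) | C#CCBr | starting material
4 | 2-hydroxy-4-methoxy-6-(prop-2-yn-1-yloxy)benzaldehyde | COc1cc(O)c(C=O)c(OCC#C)c1 | intermediate
5 | 7-hydroxy-5-methoxy-2H-chromene-8-carbaldehyde | COc1cc(O)c(C=O)c2c1C=CCO2 | intermediate
6 | 4-bromobenzene-1,3-diol | Oc1ccc(Br)c(O)c1 | starting material
7 | 2-bromo-5-(tert-butyldimethylsilyloxy)phenol | Oc1cc(O[Si](C)(C)C(C)(C)C)ccc1Br | intermediate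
8 | 3-chloro-3-methylbut-1-yne | C#CC(C)(C)Cl | starting material
9 | tert-butyl{4-bromo-3-[(2-methylbut-3-yn-2-yl)oxy]phenoxy}dimethylsilane | C#CC(C)(C)Oc1cc(O[Si](C)(C)C(C)(C)C)ccc1Br | intermediate
10 | tert-butyl[(8-bromo-2,2-dimethyl-2H-chromen-5-yl)oxy]dimethylsilane | CC1(C)C=Cc2c(O[Si](C)(C)C(C)(C)C)ccc(Br)c2O1 | intermediate
11 | (3R)-3-[5-(tert-butyldimethylsilyloxy)-2,2-dimethyl-2H-chromen-8-yl]-7-hydroxy-5-methoxy-3,4-dihydro-2H-chromene-8-carbaldehyde | COc1cc(O)c(C=O)c2c1C[C@H](c1ccc(O[Si](C)(C)C(C)(C)C)c3c1OC(C)(C)C=C3)CO2 | intermediate
12 | (3R)-7-hydroxy-3-(5-hydroxy-2,2-dimethyl-2H-chromen-8-yl)-5-methoxy-3,4-dihydro-2H-chromene-8-carbaldehyde | COc1cc(O)c(C=O)c2c1C[C@H](c1ccc(O)c3c1OC(C)(C)C=C3)CO2 | target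

Total step count: 8. Longest linear sequence: 5 steps (steps 1, 2, 3, 7, 8, or steps 4, 5, 6, 7, 8).

Steps most likely to fail:

1. Step 7 (the step beyond known chemistry). The carbopalladation may discriminate poorly between the two alkene faces, or formate may reduce the arylpalladium intermediate before it inserts. The fallback uses known chemistry and sets out from 5 and 10. Hydroarylation with an achiral catalyst (Pd(OAc)2, PPh3, HCO2H, i-Pr2NEt, MeCN, 70 °C) would give racemic 3-[5-(tert-butyldimethylsilyloxy)-2,2-dimethyl-2H-chromen-8-yl]-7-hydroxy-5-methoxy-3,4-dihydro-2H-chromene-8-carbaldehyde F1. Preparative chromatography on a chiral stationary phase would then separate the 3R enantiomer, so that the route is rejoined at 11.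

2. Step 3. The chelating hydroxy aldehyde may bind the cationic gold complex, or the electron-rich 2H-chromene may oligomerise under the π-acid once it has formed. The fallback sets out from 4 and drops the metal. Heating in N,N-diethylaniline at about 200 °C would lead through a propargyl Claisen [3,3] shift, a 1,5-hydrogen shift and an oxa-6π electrocyclisation to the same chromene, so that it comes back at 5; no new compound is made on the way (entry F0).

3. Step 6. The cationic gold complex may ionise the tertiary propargylic C–O bond, so that the propargyl group is lost and 7 is returned. The fallback sets out from 7 and leaves out 9. Condensation with 3-methylbut-2-enal F2 on a phenylboronic acid template (PhB(OH)2, catalytic AcOH, toluene, reflux with removal of water) would form the C–C bond at the free ortho carbon first. Oxa-6π electrocyclisation of the resulting ortho-quinone methide would then close the pyran, coming back at 10.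

Further compounds
F1 | step 7 | racemic 3-[5-(tert-butyldimethylsilyloxy)-2,2-dimethyl-2H-chromen-8-yl]-7-hydroxy-5-methoxy-3,4-dihydro-2H-chromene-8-carbaldehyde | COc1cc(O)c(C=O)c2c1CC(c1ccc(O[Si](C)(C)C(C)(C)C)c3c1OC(C)(C)C=C3)CO2
F0 | step 3 | none | none
F2 | step 6 | 3-methylbut-2-enal | CC(C)=CC=O
A1 | direct plan | 2-[2,2-dimethyl-5-(triisopropylsilyloxy)-2H-chromen-8-yl]prop-2-en-1-ol | C=C(CO)c1ccc(O[Si](C(C)C)(C(C)C)C(C)C)c2c1OC(C)(C)C=C2
A2 | direct plan | 2-({2-[2,2-dimethyl-5-(triisopropylsilyloxy)-2H-chromen-8-yl]prop-2-en-1-yl}oxy)-6-hydroxy-4-methoxybenzaldehyde | COc1cc(O)c(C=O)c(OCC(=C)c2ccc(O[Si](C(C)C)(C(C)C)C(C)C)c3c2OC(C)(C)C=C3)c1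
A3 | direct plan | 3-{2-[2,2-dimethyl-5-(triisopropylsilyloxy)-2H-chromen-8-yl]prop-2-en-1-yl}-2,6-dihydroxy-4-methoxybenzaldehyde | COc1cc(O)c(C=O)c(O)c1CC(=C)c1ccc(O[Si](C(C)C)(C(C)C)C(C)C)c2c1OC(C)(C)C=C2
A4 | direct plan | (3R)-3-[2,2-dimethyl-5-(triisopropylsilyloxy)-2H-chromen-8-yl]-7-hydroxy-5-methoxy-3,4-dihydro-2H-chromene-8-carbaldehyde | COc1cc(O)c(C=O)c2c1C[C@H](c1ccc(O[Si](C(C)C)(C(C)C)C(C)C)c3c1OC(C)(C)C=C3)CO2
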